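Of the E charged, 13.7% stands as J at the end of the north-west run, the mean of its last four readings. This reading is taken as the plateau yield j: the part of the charged E held as J once the north-west run has stopped, carried below as an estimate to flasks that stop near the top of J.

| setting | north-east | north-west | oak | elm | birch | larch | cedar |
|---|---|---|---|---|---|---|---|
| E | 1.3 × 10⁻⁴ M | 0.0017 M | 1.5 × 10⁻⁴ M | 5.0 × 10⁻⁴ M | 0.0020 M | 0.0010 M | 2.5 × 10⁻⁴ M |
| X | 0.65 mM | 0.65 mM | 0.650 mM | 0.650 mM | 0.650 mM | 0.650 mM | 0.650 mM |
| remark | run made earlier | run made earlier |  |  |  |  |  |
| time |  |  | 4.0 min | 4.0 min | 4.0 min | 4.0 min | 4.0 min |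
| volume of the second phase over the first |  |  | 2.0 | 2.0 | 2.0 | 2.0 | 2.0 |

- north-east (time / min: J / %, D / %): 0.200: 12.0, 4.8; 0.667: 12.6, 35.8; 1.00: 9.3, 50.0; 1.50: 6.4, 64.4; 2.50: 3.8, 77.8; 3.00: 3.1, 81.6; 4.00: 1.5, 87.3
- north-west (time / min: J / %, D / %): 0.500: 10.4, 3.7; 1.00: 13.0, 8.4; 1.50: 13.5, 10.6; 2.50: 13.6, 12.0; 3.00: 13.7, 12.1; 4.00: 13.9, 11.9

(scatter of a reading: 0.5 percentage points)

- ranking by share of J in all that became J or D, from high to low, at 4.0 min (oak / elm / birch / larch / cedar)
- the share of J in all that became J or D of the flask you put first, at 4.0 min
- the share of J in all that became J or D of the flask you put last, at 4.0 min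

- in the second phase: X; everything else is in the first
- charges count per volume of the first phase; a concentration in a rate is the amount of a species over the volume of its own phase; every rate counts per litre of the first phase
- the earlier runs hold the two phases in the same ratio of volumes as the flask asked about

J appears first and D grows from it, so the path is consecutive; counting one X per J and two per D, the north-west readings give J + 2D = 0.641 mM, close to the 0.65 mM of X charged, so X is the limiting reagent there.

A second way to j is the top of J in the north-east run, whose highest reading is 12.6%. The two ways part by 1.1 percentage points against a scatter of 0.5 points. The north-east figure is the weaker: it is one reading, and the top may lie in the gap after 0.200 min, whereas four north-west readings lie flat.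

With b the X charged per E charged, the count at the stop gives D = (b − j)/2, so the share of J is 2j/(j + b), provided the stop falls near the top of J. Birch has b = 0.325, which gives 59.2%. Cedar has b = 2.60 and oak 4.33, both above the 2 X that this count gives to each E taken through to D. Oak is charged close to the north-east run, whose readings at 4.00 min give a share of 1.69%, from a J reading of 1.5% with a scatter of 0.5 points. Ranking by rising b gives the same order as the forecast.

The forecast gives birch > larch > elm > cedar > oak, with 58% (54% to 62%) for birch and 2.5% (1.4% to 4%) for oak: “Birch runs out of X at about 23% conversion, giving a J share near 58%.” The reckoning here gives a higher share than the forecast for birch and a lower one for oak.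

The flasks give birch > larch > elm > cedar > oak, with 57.8% for birch and 2.73% for oak.

    G ⇌ X, rate k1*([G] - [X]/K1) per volume of the first phase (partition coefficient = 1.10, kL = 0.0640 /s)
    E + G → J (k = 230 /M/s)
    G + J → D (k = 680 /M/s)
    2 G → Q (k = 91.0 /M/s)
    E ⇌ Z (K = 0.690, k = 0.0160 /s)

At 4.00 min birch holds J at 13.1% and D at 9.54%, with 0.256% of its X left, and its share lies 1.4 points below the 59.2% reckoned from j. A neighbour like birch but charged with 0.0012 M of E has b = 0.542, so j gives it a share of 40.3%. That flask gives 42.0%, holding J at 14.1% and D at 19.4% at 4.00 min.

(The readings stem from a simulated flask from invented constants; noise was put on by code.)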